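The decalin locants follow the name of 24: C1 (quaternary, CH2–quinone), C2 (CHMe), C3, C4, C4a (CH), C5 (C=CH2), C8a (quaternary). Ring B is disconnected at C3–C4. This is the only bond of ring B between two unsubstituted methylenes, and it lies opposite the crowded C1–C8a bond. C2, C1 and C8a can therefore be set on monocyclic ring A. A C5 ketone, the latent exocyclic methylene, makes C4 the terminus of an α-methylene ketone. The key step is a 6-endo radical conjugate addition of a primary C3 radical to C4. It closes ring B and sets C4a in one operation. Its precursor is a 2-methylidenecyclohexanone carrying an open-chain iodide.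

Key step: step 10

Remark: 1, 3 and 12 are taken as catalogue compounds; centres that a later step erases (lactone α-carbon of 8, anomeric carbon of 11, carbinol carbon of 14, peroxy-bearing carbon of 17 and 18) are inconsequential and are left undefined in the SMILES where no single configuration is expected.

Step 1
Reactants: 1 2,3-dimethylcyclohex-2-en-1-one
Product: 2 (1R)-2,3-dimethylcyclohex-2-en-1-ol
Conditions: (S)-Me-CBS (10 mol %), BH3·SMe2, THF, −20 °C; MeOH, aq. work-up
Reagents that add atoms: none
Why: Corey–Bakshi–Shibata reduction: with the tetrasubstituted alkenyl arm as the large group and the ring CH2 as the small group, the (S)-catalyst should deliver hydride to the face that gives the (R)-carbinol, from which the ring quaternary carbon is later relayed.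

Step 2
Reactants: 3 (4R)-4-methyldihydrofuran-2(3H)-one
Product: 5 (4R)-2,2-dimethoxy-4-methyltetrahydrofuran, via O-methyl lactonium tetrafluoroborate 4 (not isolated)
Conditions: Me3O·BF4, CH2Cl2, rt; NaOMe, MeOH, −78 → 0 °C
Reagents that add atoms: trimethyloxonium tetrafluoroborate C[O+](C)C.F[B-](F)(F)F; sodium methoxide C[O-].[Na+]
Why: Meerwein O-methylation of the lactone carbonyl, then capture of the dialkoxycarbenium ion 4 by methoxide, is the standard route to cyclic orthoesters, and the purchased C4 stereocentre is not involved.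

Step 3
Reactants: 2 (1R)-2,3-dimethylcyclohex-2-en-1-ol; 5 (4R)-2,2-dimethoxy-4-methyltetrahydrofuran
Product: 8 (3S,4R)-3-[(1R)-1,2-dimethylcyclohex-2-en-1-yl]-4-methyldihydrofuran-2(3H)-one, via mixed orthoester 6 (not isolated), via cyclic ketene acetal 7 (not isolated)
Conditions: 5 (3 equiv), pivalic acid (10 mol %), xylenes, 140 °C, MeOH distilled off
Reagents that add atoms: none
Why: Johnson-type orthoester Claisen rearrangement with a cyclic orthoester: alcohol exchange (6), loss of methanol (7) and a suprafacial [3,3] shift across the ring face that carried the C–O bond transfer the configuration of 2 completely to the new quaternary carbon, while the lactone α-centre (trans isomer expected) is erased in step 4.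

Step 4
Reactants: 8 (3S,4R)-3-[(1R)-1,2-dimethylcyclohex-2-en-1-yl]-4-methyldihydrofuran-2(3H)-one
Product: 10 (3R,4R)-3-[(1S)-1,2-dimethylcyclohex-2-en-1-yl]-3,4-dimethyldihydrofuran-2(3H)-one, via lithium enolate 9 (not isolated)
Conditions: LDA, THF, −78 °C; MeI, DMPU, −78 → −20 °C
Reagents that add atoms: iodomethane CI
Why: Lactone enolate alkylation under 1,2-induction: iodomethane should attack the planar five-membered enolate 9 anti to the neighbouring ring methyl group, which sets the second quaternary centre with the cyclohexenyl group cis to that methyl.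

Step 5
Reactants: 10 (3R,4R)-3-[(1S)-1,2-dimethylcyclohex-2-en-1-yl]-3,4-dimethyldihydrofuran-2(3H)-one
Product: 11 (3R,4R)-3-[(1S)-1,2-dimethylcyclohex-2-en-1-yl]-3,4-dimethyltetrahydrofuran-2-ol (anomers)
Conditions: DIBAL-H, CH2Cl2, −78 °C; Rochelle salt
Reagents that add atoms: none
Why: Partial DIBAL-H reduction of a γ-lactone: the tetrahedral aluminate is stable at −78 °C, so reduction should stop at the lactol, and the alkene is inert.

Step 6
Reactants: 11 (3R,4R)-3-[(1S)-1,2-dimethylcyclohex-2-en-1-yl]-3,4-dimethyltetrahydrofuran-2-ol; 12 1,2,4,5-tetramethoxybenzene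
Product: 14 (2R,3R)-2-[(1S)-1,2-dimethylcyclohex-2-en-1-yl]-2,3-dimethyl-1-(2,3,5,6-tetramethoxyphenyl)butane-1,4-diol (both C1 epimers), via aryllithium 13 (not isolated)
Conditions: 12, n-BuLi, THF, 0 °C; then 11 (0.45 equiv), −78 → 0 °C; H2O
Reagents that add atoms: none
Why: Directed ortho-lithiation of 12, then 1,2-addition of the aryllithium to the open hydroxy-aldehyde form of the lactolate (the first equivalent acts as base); the new carbinol centre is removed in step 7, so its configuration does not matter.

Step 7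
Reactants: 14 (2R,3R)-2-[(1S)-1,2-dimethylcyclohex-2-en-1-yl]-2,3-dimethyl-1-(2,3,5,6-tetramethoxyphenyl)butane-1,4-diol
Product: 15 (2R,3R)-3-[(1S)-1,2-dimethylcyclohex-2-en-1-yl]-2,3-dimethyl-4-(2,3,5,6-tetramethoxyphenyl)butan-1-ol
Conditions: Li, NH3(l)/THF, −78 → −33 °C; solid NH4Cl
Reagents that add atoms: none
Why: Dissolving-metal benzylic hydrogenolysis: electron transfer to the arene expels the benzylic oxygen once NH4Cl protonates the alkoxide, whereas the primary alkoxide, the isolated trisubstituted alkene and the electron-rich ring should not be reduced.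

Step 8
Reactants: 15 (2R,3R)-3-[(1S)-1,2-dimethylcyclohex-2-en-1-yl]-2,3-dimethyl-4-(2,3,5,6-tetramethoxyphenyl)butan-1-ol
Product: 16 3-{(2R,3R)-2-[(1S)-1,2-dimethylcyclohex-2-en-1-yl]-4-iodo-2,3-dimethylbutyl}-1,2,4,5-tetramethoxybenzene
Conditions: I2, PPh3, imidazole, CH2Cl2, 0 °C → rt
Reagents that add atoms: iodine II
Why: Appel-type (Garegg–Samuelsson) iodination: SN2 displacement of the alkoxyphosphonium ion at the only hydroxyl-bearing carbon, which is not stereogenic.

Step 9
Reactants: 16 3-{(2R,3R)-2-[(1S)-1,2-dimethylcyclohex-2-en-1-yl]-4-iodo-2,3-dimethylbutyl}-1,2,4,5-tetramethoxybenzene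
Product: 19 (3R)-3-[(2R,3R)-4-iodo-2,3-dimethyl-1-(2,3,5,6-tetramethoxyphenyl)butan-2-yl]-3-methyl-2-methylidenecyclohexan-1-one, via allylic hydroperoxide 17 (not isolated), via allylic peroxyacetate 18 (not isolated)
Conditions: O2, TPP (cat.), visible light, Ac2O, pyridine, DMAP (cat.), CH2Cl2, 0 °C → rt
Reagents that add atoms: oxygen O=O
Why: Schenck ene reaction followed by a Kornblum–DeLaMare-type elimination in one pot: singlet oxygen should bond to the CH terminus of the alkene, remote from the quaternary carbon, and take hydrogen from the methyl group geminal to that bulky substituent, and acetylation–elimination of 17 via 18 turns the secondary hydroperoxide into the ketone.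

Step 10
Reactants: 19 (3R)-3-[(2R,3R)-4-iodo-2,3-dimethyl-1-(2,3,5,6-tetramethoxyphenyl)butan-2-yl]-3-methyl-2-methylidenecyclohexan-1-one
Product: 20 (4aS,5R,6S,8aR)-4a,5,6-trimethyl-5-[(2,3,5,6-tetramethoxyphenyl)methyl]octahydronaphthalen-1(2H)-one
Conditions: Bu3SnH (1.3 equiv, syringe pump), Et3B (cat.), air, PhMe (5 mM), 0 °C
Reagents that add atoms: none
Why: Tin-hydride-mediated intramolecular Giese reaction (locants of 24): Bu3Sn• abstracts iodine from 19 and the nucleophilic primary C3 radical adds to the unsubstituted terminus C4 of the exocyclic enone. Ring B closes in the 6-endo-trig mode, because the 5-exo alternative would attack the fully substituted and electronically mismatched α-carbon C4a next to quaternary C8a, and the two contiguous quaternary carbons of the tether (Thorpe–Ingold effect) together with slow hydride addition favour cyclisation over premature reduction. The closest known reaction type is the 6-endo cyclisation of 5-acylhex-5-enyl radicals onto α-methylene ketones. The only new stereocentre, C4a, arises when the planar α-keto radical takes hydrogen from Bu3SnH: its β face carries the vicinal C8a methyl and, in the ring-B half-chair that avoids the C2-Me/C8a-Me syn-axial contact, the syn-axial C1 methyl, so hydrogen should enter from the α face and give the trans-decalone. C2, C1 and C8a are spectators and cannot be scrambled. The conditions are neutral, which matters because the trans ketone is a kinetic product that acid or base could epimerise at C4a.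

Step 11
Reactants: 20 (4aS,5R,6S,8aR)-4a,5,6-trimethyl-5-[(2,3,5,6-tetramethoxyphenyl)methyl]octahydronaphthalen-1(2H)-one
Product: 21 1,2,4,5-tetramethoxy-3-{[(1R,2S,4aS,8aS)-1,2,8a-trimethyl-5-methylidenedecahydronaphthalen-1-yl]methyl}benzene
Conditions: Zn, CH2Br2, TiCl4, THF/CH2Cl2, 0 °C → rt
Reagents that add atoms: dibromomethane BrCBr
Why: Takai–Lombardo methylenation: the non-basic gem-dimetallic reagent adds to the ketone faster than it enolises it, so the kinetic configuration of the ring-fusion CH should be carried unchanged into the alkene, where it is fixed for good.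

Step 12
Reactants: 21 1,2,4,5-tetramethoxy-3-{[(1R,2S,4aS,8aS)-1,2,8a-trimethyl-5-methylidenedecahydronaphthalen-1-yl]methyl}benzene
Product: 22 2,5-dimethoxy-3-{[(1R,2S,4aS,8aS)-1,2,8a-trimethyl-5-methylidenedecahydronaphthalen-1-yl]methyl}cyclohexa-2,5-diene-1,4-dione
Conditions: (NH4)2Ce(NO3)6, MeCN/H2O, 0 °C
Reagents that add atoms: water O
Why: Oxidative demethylation with cerium(IV): two one-electron oxidations and attack of water on a para pair of methoxy-bearing carbons give the quinone, both para pairs of the symmetric arene lead to the same product, and the 1,1-disubstituted alkene should survive at 0 °C.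

Step 13
Reactants: 22 2,5-dimethoxy-3-{[(1R,2S,4aS,8aS)-1,2,8a-trimethyl-5-methylidenedecahydronaphthalen-1-yl]methyl}cyclohexa-2,5-diene-1,4-dione
Product: 24 2-hydroxy-5-methoxy-3-{[(1R,2S,4aS,8aS)-1,2,8a-trimethyl-5-methylidenedecahydronaphthalen-1-yl]methyl}cyclohexa-2,5-diene-1,4-dione, via potassium quinonate 23 (not isolated)
Conditions: KOH (aq.), MeOH, rt; cold dilute HCl to pH 3
Reagents that add atoms: potassium hydroxide [K+].[OH-]
Why: Regioselective saponification of a vinylogous ester by addition–elimination: the methoxy group flanked by the neopentyl-type side chain is twisted out of conjugation, so its carbon is the more electrophilic one, and the quinonate 23 formed is deactivated towards a second hydrolysis.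

Compound list
1 | 2,3-dimethylcyclohex-2-en-1-one | CC1=C(C)C(=O)CCC1 | starting material
2 | (1R)-2,3-dimethylcyclohex-2-en-1-ol | O[C@@H]1CCCC(C)=C1C | intermediate
3 | (4R)-4-methyldihydrofuran-2(3H)-one | O=C1C[C@H](CO1)C | starting material
4 | (3R)-5-methoxy-3-methyl-3,4-dihydro-2H-furan-1-ium tetrafluoroborate | COC=1C[C@H](C[O+]=1)C.F[B-](F)(F)F | intermediate
5 | (4R)-2,2-dimethoxy-4-methyltetrahydrofuran | COC1(OC)C[C@H](CO1)C | intermediate
6 | (4R)-2-{[(1R)-2,3-dimethylcyclohex-2-en-1-yl]oxy}-2-methoxy-4-methyltetrahydrofuran (C2 epimers) | COC1(O[C@@H]2CCCC(C)=C2C)C[C@H](CO1)C | intermediate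
7 | (3R)-5-{[(1R)-2,3-dimethylcyclohex-2-en-1-yl]oxy}-3-methyl-2,3-dihydrofuran | C[C@H]1COC(O[C@@H]2CCCC(C)=C2C)=C1 | intermediate
8 | (3S,4R)-3-[(1R)-1,2-dimethylcyclohex-2-en-1-yl]-4-methyldihydrofuran-2(3H)-one | C1=C(C)[C@@](C)([C@H]([C@H](CO2)C)C2=O)CCC1 | intermediate
9 | lithium enolate of 8 | C1=C(C)[C@@](C)(C2=C(O[Li])OC[C@@H]2C)CCC1 | intermediate
10 | (3R,4R)-3-[(1S)-1,2-dimethylcyclohex-2-en-1-yl]-3,4-dimethyldihydrofuran-2(3H)-one | C1=C(C)[C@@](C)([C@]([C@H](CO2)C)(C)C2=O)CCC1 | intermediate
11 | (3R,4R)-3-[(1S)-1,2-dimethylcyclohex-2-en-1-yl]-3,4-dimethyltetrahydrofuran-2-ol (anomers) | C1=C(C)[C@@](C)([C@]([C@H](CO2)C)(C)C2O)CCC1 | intermediate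
12 | 1,2,4,5-tetramethoxybenzene | COc1cc(OC)c(OC)cc1OC | starting material
13 | (2,3,5,6-tetramethoxyphenyl)lithium | [Li]c1c(OC)c(OC)cc(OC)c1OC | intermediate
14 | (2R,3R)-2-[(1S)-1,2-dimethylcyclohex-2-en-1-yl]-2,3-dimethyl-1-(2,3,5,6-tetramethoxyphenyl)butane-1,4-diol (C1 epimers) | C1=C(C)[C@@](C)([C@]([C@H](CO)C)(C)C(O)c2c(OC)c(OC)cc(OC)c2OC)CCC1 | intermediate
15 | (2R,3R)-3-[(1S)-1,2-dimethylcyclohex-2-en-1-yl]-2,3-dimethyl-4-(2,3,5,6-tetramethoxyphenyl)butan-1-ol | C1=C(C)[C@@](C)([C@]([C@H](CO)C)(C)Cc2c(OC)c(OC)cc(OC)c2OC)CCC1 | intermediate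
16 | 3-{(2R,3R)-2-[(1S)-1,2-dimethylcyclohex-2-en-1-yl]-4-iodo-2,3-dimethylbutyl}-1,2,4,5-tetramethoxybenzene | C1=C(C)[C@@](C)([C@]([C@H](CI)C)(C)Cc2c(OC)c(OC)cc(OC)c2OC)CCC1 | intermediate
17 | allylic hydroperoxide: 19 with CH–OOH in place of C=O | OOC1CCC[C@](C)([C@]([C@H](CI)C)(C)Cc2c(OC)c(OC)cc(OC)c2OC)C1=C | intermediate
18 | peroxyacetate of 17 | CC(=O)OOC1CCC[C@](C)([C@]([C@H](CI)C)(C)Cc2c(OC)c(OC)cc(OC)c2OC)C1=C | intermediate
19 | (3R)-3-[(2R,3R)-4-iodo-2,3-dimethyl-1-(2,3,5,6-tetramethoxyphenyl)butan-2-yl]-3-methyl-2-methylidenecyclohexan-1-one | O=C1CCC[C@](C)([C@]([C@H](CI)C)(C)Cc2c(OC)c(OC)cc(OC)c2OC)C1=C | intermediate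
20 | (4aS,5R,6S,8aR)-4a,5,6-trimethyl-5-[(2,3,5,6-tetramethoxyphenyl)methyl]octahydronaphthalen-1(2H)-one | O=C1CCC[C@@]2(C)[C@H]1CC[C@H](C)[C@@]2(C)Cc1c(OC)c(OC)cc(OC)c1OC | intermediate
21 | 1,2,4,5-tetramethoxy-3-{[(1R,2S,4aS,8aS)-1,2,8a-trimethyl-5-methylidenedecahydronaphthalen-1-yl]methyl}benzene | C=C1CCC[C@@]2(C)[C@H]1CC[C@H](C)[C@@]2(C)Cc1c(OC)c(OC)cc(OC)c1OC | intermediate
22 | 2,5-dimethoxy-3-{[(1R,2S,4aS,8aS)-1,2,8a-trimethyl-5-methylidenedecahydronaphthalen-1-yl]methyl}cyclohexa-2,5-diene-1,4-dione | C=C1CCC[C@@]2(C)[C@H]1CC[C@H](C)[C@@]2(C)CC1=C(OC)C(=O)C=C(OC)C1=O | intermediate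
23 | potassium salt of 24 | C=C1CCC[C@@]2(C)[C@H]1CC[C@H](C)[C@@]2(C)CC1=C([O-])C(=O)C=C(OC)C1=O.[K+] | intermediate
24 | 2-hydroxy-5-methoxy-3-{[(1R,2S,4aS,8aS)-1,2,8a-trimethyl-5-methylidenedecahydronaphthalen-1-yl]methyl}cyclohexa-2,5-diene-1,4-dione | C=C1CCC[C@@]2(C)[C@H]1CC[C@H](C)[C@@]2(C)CC1=C(O)C(=O)C=C(OC)C1=O | target

Total steps: 13. Longest linear sequence: 12 (steps 1 and 3–13; step 2 is a one-step branch).

**Steps most likely to fail**

Step 10. Two things could go wrong.
- Hydrogen transfer to the planar α-keto radical could occur on the β face.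
- The kinetic trans ketone could epimerise at the ring fusion during tin removal. The cis-fused ketone relieves the syn-axial methyl pair and is probably the more stable epimer.

Step 9. The very electron-rich arene could quench or consume singlet oxygen, and light could cleave the C–I bond, so that the ene reaction stalls.

Step 3. Acid-induced ionisation and dehydration of the tetrasubstituted allylic alcohol, or ring-opening of the cyclic orthoester, could outrun exchange and rearrangement. The fallback is an Ireland–Claisen rearrangement under basic conditions. It sets out from 2 and 3 and returns at 8.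
- Saponification of 3, silylation with TESCl and cleavage of the silyl ester give the silyloxy acid F1.
- DCC/DMAP esterification with 2 gives the allylic ester F2.
- LDA/TMSCl at −78 °C gives the silyl ketene acetal F3.
- Warming to 65 °C effects the suprafacial [3,3] shift to the trimethylsilyl ester F4.
- 1 M HCl in THF removes both silyl groups, with spontaneous lactonisation to 8.

Further compounds
F1 | step 3 | silyloxy acid, (3R)-3-methyl-4-[(triethylsilyl)oxy]butanoic acid | OC(=O)C[C@H](CO[Si](CC)(CC)CC)C
F2 | step 3 | allylic ester, (1R)-2,3-dimethylcyclohex-2-en-1-yl (3R)-3-methyl-4-[(triethylsilyl)oxy]butanoate | O=C(C[C@H](CO[Si](CC)(CC)CC)C)O[C@@H]1CCCC(C)=C1C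
F3 | step 3 | silyl ketene acetal, O-trimethylsilyl ketene acetal of F2 | C[Si](C)(C)OC(=C[C@H](CO[Si](CC)(CC)CC)C)O[C@@H]1CCCC(C)=C1C
F4 | step 3 | trimethylsilyl ester, trimethylsilyl (3R)-2-[(1R)-1,2-dimethylcyclohex-2-en-1-yl]-3-methyl-4-[(triethylsilyl)oxy]butanoate (C2 epimers) | C[Si](C)(C)OC(=O)C([C@H](CO[Si](CC)(CC)CC)C)[C@@]1(C)CCCC=C1C
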